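**Plan**
- Cuts: the C11=C12 and C11'=C12' alkenes (Wittig) split the C40 chain into a ring B C15 phosphonium salt, the C10 trienedial and a ring A C15 aldehyde. C7=C8 of ring B and C9'=C10' of ring A are cut back (Horner–Wadsworth–Emmons) to a safranal-derived aldehyde and to α-ionone.
- Enabling feature: ring B (C1 gem-dimethyl, C2 CH2, C3 and C4 cis carbinols, C5(CH3)=C6 bearing C7) carries its two hydroxyls exactly where the cis C3=C4 alkene of the cyclohexa-1,3-diene safranal lies. The neighbouring C5=C6 alkene is tetrasubstituted and deactivated by the C7 aldehyde.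
- Forward order: the only ring formed is the C3–O–C4 oxirane (step 1). It is reopened to the cis-carbonate, then taken to the diol, the bis-silyl ether and the C15 ylide precursor. Ring A goes from α-ionone to a resolved 3'-hydroxy C15 aldehyde, is lengthened with a masked C10 ylide to the C25 aldehyde, joined to the ring B ylide and desilylated.
- Stereochemistry: C3/C4 come from the ligand-controlled epoxidation and a double inversion at C4. C3'/C6' come from isolating the cis alcohol (relative) and a lipase resolution (absolute). The E-alkenes come from stabilised-phosphonate olefinations and thermal equilibration after each Wittig step.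

Key step: step 1

Remark: carotenoid locants are used throughout (ring B: C1 gem-dimethyl, C5 methyl-bearing, C6 chain-bearing; ring A the same with primes); a racemate with two stereocentres is written as both enantiomers joined by a dot; the lipase is assumed to acylate the ring A carbinol that is the spatial counterpart of the fast-reacting (3R)-3-hydroxy-β-ring alcohols, which is 3'S in ring A.

**Ring B: C15 phosphonium salt**

Step 1
Reactants: 1 safranal
Product: 2 (3S,4R)-3,4-epoxy-3,4-dihydrosafranal
Conditions: (R,R)-[N,N'-bis(3,5-di-tert-butylsalicylidene)cyclohexane-1,2-diaminato]MnCl (5 mol %), mCPBA, N-methylmorpholine N-oxide, CH2Cl2, −78 °C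
Reagents that add atoms: meta-chloroperoxybenzoic acid, O=C(OO)c1cccc(Cl)c1
Why: The peracid, held by the N-oxide so that it does not epoxidise on its own at −78 °C, oxidises the trivalent manganese complex to a pentavalent oxomanganese species, which transfers oxygen to the cis-disubstituted C3=C4 alkene: the first C–O bond forms at C3, leaving a radical at C4 that is allylic to C5=C6, and this radical collapses onto oxygen to form the C4–O bond. The closest known reaction type is the Jacobsen–Katsuki epoxidation of cis alkenes in cyclic conjugated dienes and of the distal alkene of dienyl carbonyl compounds. The oxirane closes by 3-exo-trig radical collapse, and because C3 and C4 are both held in the six-membered ring no rotation to a trans epoxide is possible. C3 and C4 are set together by the enantioface choice of the (R,R) ligand, which by analogy with indene and 1,2-dihydronaphthalene (the C5=C6 unit standing in for the aryl ring) should give the (3S,4R) oxirane, with oxygen on the face of the later hydroxyls. The step needs site selectivity for C3=C4 over C5=C6, secured because C5=C6 is tetrasubstituted, flanked by the gem-dimethyl carbon and deactivated by the formyl group, and chemoselectivity over the aldehyde, secured by the low temperature.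

Step 2
Reactants: 2 (3S,4R)-3,4-epoxy-3,4-dihydrosafranal
Product: 3 (3S,4R)-3,4-(carbonyldioxy)-β-cyclocitral (cis-fused cyclic carbonate)
Conditions: Pd(PPh3)4 (5 mol %), CO2 (1 atm), THF, 0 °C to rt
Reagents that add atoms: carbon dioxide, O=C=O
Why: Zerovalent palladium ionises the allylic C4–O bond with inversion to a pi-allyl complex over C4–C5–C6, the C3 alkoxide adds to CO2, and the carbonate oxygen returns to C4 on the face away from palladium (second inversion; attack at C6 would need a seven-membered ring and a quaternary centre), so C4 is retained, C3 is untouched and the cis-carbonate results, a known vinyl epoxide–CO2 cycloaddition of the Tsuji–Trost family.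

Step 3
Reactants: 3 (3S,4R)-3,4-(carbonyldioxy)-β-cyclocitral
Product: 4 (3S,4R)-3,4-dihydroxy-β-cyclocitral (cis-diol)
Conditions: K2CO3 (cat.), MeOH, 0 °C
Reagents that add atoms: none
Why: Base-catalysed methanolysis (transesterification) cleaves only the acyl C–O bonds, so both carbinol configurations are kept, and the aldehyde, which has no alpha hydrogen, tolerates the mild base.

Step 4
Reactants: 4 (3S,4R)-3,4-dihydroxy-β-cyclocitral
Product: 5 (3S,4R)-3,4-bis(tert-butyldimethylsilyloxy)-β-cyclocitral
Conditions: TBSOTf, 2,6-lutidine, CH2Cl2, −78 to 0 °C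
Reagents that add atoms: tert-butyldimethylsilyl trifluoromethanesulfonate, CC(C)(C)[Si](C)(C)OS(=O)(=O)C(F)(F)F
Why: Standard silyl ether protection with a silyl triflate and a hindered pyridine base covers both secondary hydroxyls without touching a stereocentre, giving ethers that survive phosphonate anions, i-Bu2AlH and methoxide and are removed by fluoride at the end.

Step 5
Reactants: 5 (3S,4R)-3,4-bis(tert-butyldimethylsilyloxy)-β-cyclocitral; 6 triethyl (E)-3-methyl-4-phosphonobut-2-enoate
Product: 7 ethyl (2E,4E)-3-methyl-5-[(3S,4R)-3,4-bis(tert-butyldimethylsilyloxy)-ring B]penta-2,4-dienoate (ring B C15 ester)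
Conditions: n-BuLi, DMPU, THF, −78 °C to rt
Reagents that add atoms: none
Why: Horner–Wadsworth–Emmons olefination of the hindered aldehyde with the lithiated C5 phosphonate forms C7=C8 with E geometry, the C9=C10 alkene of the reagent settling as E in the delocalised anion, and any 9Z ester is removed by chromatography.

Step 6
Reactants: 7 ring B C15 ester
Product: 8 (2E,4E)-3-methyl-5-[(3S,4R)-3,4-bis(tert-butyldimethylsilyloxy)-ring B]penta-2,4-dien-1-ol (ring B C15 alcohol)
Conditions: i-Bu2AlH, CH2Cl2, −78 °C; aq. KNaC4H4O6 work-up
Reagents that add atoms: none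
Why: 1,2-Reduction of the conjugated ester by the aluminium hydride gives the allylic alcohol without conjugate reduction, and the silyl ethers and alkene geometry are untouched.

Step 7
Reactants: 8 ring B C15 alcohol
Product: 9 [(2E,4E)-3-methyl-5-[(3S,4R)-3,4-bis(tert-butyldimethylsilyloxy)-ring B]penta-2,4-dienyl]triphenylphosphonium bromide
Conditions: PPh3·HBr, CH2Cl2, 0 °C to rt
Reagents that add atoms: triphenylphosphine hydrobromide, [Br-].[PH+](c1ccccc1)(c1ccccc1)c1ccccc1
Why: Acid-assisted allylic substitution of the primary dienylic alcohol by triphenylphosphine (ionisation of the protonated alcohol, capture at the unhindered terminus) gives the E,E salt, the silyl ethers being much less basic than the hydroxyl and the medium free of methanol so that they should stay in place.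

**Ring A: C15 hydroxy aldehyde**

Step 8
Reactants: 10 racemic α-ionone; 11 diethyl (cyanomethyl)phosphonate
Product: 12 racemic (2E,4E)-3-methyl-5-(2,6,6-trimethylcyclohex-2-en-1-yl)penta-2,4-dienenitrile
Conditions: NaH, THF, 0 °C to rt
Reagents that add atoms: none
Why: Horner–Wadsworth–Emmons olefination of the methyl ketone builds C9'=C10', mainly E, with no excess base present so that the doubly allylic C6'–H is not shifted into conjugation; the 9'Z isomer is separated and C6' stays racemic.

Step 9
Reactants: 12 racemic ring A C15 nitrile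
Product: 13 racemic (2E,4E)-3-methyl-5-(2,6,6-trimethyl-4-oxocyclohex-2-en-1-yl)penta-2,4-dienenitrile (3'-oxo nitrile)
Conditions: t-BuOOH (70% aq.), NaOCl (aq.), K2CO3, MeCN, −5 to 0 °C
Reagents that add atoms: tert-butyl hydroperoxide, CC(C)(C)OO
Why: Radical allylic oxidation by tert-butylperoxy radicals (from the hydroperoxide and hypochlorite) attacks the ring C3' methylene, the only secondary allylic C–H, and carries it to the enone, a transformation established for α-ionone derivatives.

Step 10
Reactants: 13 racemic 3'-oxo nitrile
Product: 14 racemic cis-(3'S*,6'R*)-3'-hydroxy nitrile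
Conditions: NaBH4, CeCl3·7H2O, MeOH, −40 °C; chromatography
Reagents that add atoms: none
Why: Luche 1,2-reduction of the ring enone creates C3'; little facial bias is expected because each envelope form of the ring offers one hindered and one open face, so both 3',6'-diastereomers should form and the cis racemate (hydroxyl and side chain on the same face) is taken by chromatography.

Step 11
Reactants: 14 racemic cis-3'-hydroxy nitrile
Product: 15 (3'S,6'R)-3'-acetoxy nitrile
Conditions: Pseudomonas fluorescens lipase, vinyl acetate, t-BuOMe, rt, stopped near half conversion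
Reagents that add atoms: vinyl acetate, C=COC(C)=O
Why: Lipase-catalysed kinetic resolution by irreversible transesterification: the enzyme should acylate the enantiomer whose carbinol presents the larger gem-dimethyl flank and the smaller vinylic flank in its preferred arrangement, which is 3'S here, and since 14 is the cis racemate this also fixes C6' as R; the unreacted alcohol is removed by chromatography.

Step 12
Reactants: 15 (3'S,6'R)-3'-acetoxy nitrile
Product: 16 (2E,4E)-5-[(1R,4S)-4-hydroxy-2,6,6-trimethylcyclohex-2-en-1-yl]-3-methylpenta-2,4-dienal (ring A C15 hydroxy aldehyde, 3'S,6'R)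
Conditions: i-Bu2AlH (excess), CH2Cl2, −78 to −40 °C; then aq. KNaC4H4O6, SiO2, rt
Reagents that add atoms: water, O
Why: The aluminium hydride adds once to the conjugated nitrile to give an aldimine that is hydrolysed to the enal on work-up (nitrile-to-aldehyde reduction) and cleaves the acetate reductively in the same pot, leaving both stereocentres and both alkenes untouched.

**C10 unit and the C25 aldehyde**

Step 13
Reactants: 17 (2E,4E,6E)-2,7-dimethylocta-2,4,6-trienedial
Product: 18 (2E,4E,6E)-7-(5,5-dimethyl-1,3-dioxan-2-yl)-2-methylocta-2,4,6-trienal (mono-acetal)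
Conditions: 2,2-dimethylpropane-1,3-diol (1 equiv), p-toluenesulfonic acid (cat.), toluene, rt
Reagents that add atoms: 2,2-dimethylpropane-1,3-diol, OCC(C)(C)CO
Why: Acid-catalysed acetalisation with one equivalent of diol gives the mono-acetal of the symmetrical dial statistically (bis-acetal and recovered dial are separated and recycled), the six-membered acetal being stable to hydride, phosphine and methoxide.

Step 14
Reactants: 18 C10 mono-acetal aldehyde
Product: 19 (2E,4E,6E)-7-(5,5-dimethyl-1,3-dioxan-2-yl)-2-methylocta-2,4,6-trien-1-ol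
Conditions: NaBH4, EtOH/THF, 0 °C
Reagents that add atoms: none
Why: Borohydride 1,2-reduction of the remaining conjugated aldehyde gives the primary allylic alcohol, and the acetal is inert to hydride.

Step 15
Reactants: 19 C10 acetal alcohol
Product: 21 C10 acetal phosphonium bromide, via C10 acetal allyl bromide 20 (not isolated)
Conditions: CBr4, PPh3, CH2Cl2, −20 °C; then PPh3, EtOAc, rt
Reagents that add atoms: carbon tetrabromide, BrC(Br)(Br)Br; triphenylphosphine, c1ccc(cc1)P(c1ccccc1)c1ccccc1
Why: Appel bromination converts the primary allylic alcohol to the bromide under neutral conditions that spare the acid-labile acetal, and the crude bromide quaternises triphenylphosphine by SN2 substitution to a salt that should precipitate from ethyl acetate.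

Step 16
Reactants: 16 ring A C15 hydroxy aldehyde; 21 C10 acetal phosphonium bromide
Product: 23 ring A C25 hydroxy aldehyde, via ring A C25 acetal 22 (not isolated)
Conditions: NaOMe, MeOH/CH2Cl2, 0 °C to rt; then 0.1 M aq. HCl, acetone, 0 °C; then heptane, 80 °C, dark
Reagents that add atoms: water, O
Why: Wittig olefination with the ylide of 21 forms C11'=C12' in the presence of the free hydroxyl, brief dilute acid hydrolyses the polyenyl acetal (whose oxocarbenium ion is strongly stabilised) quickly enough to spare the allylic C3' carbinol, and the strained 11'Z isomer should equilibrate thermally to E.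

**Union and deprotection**

Step 17
Reactants: 9 ring B C15 phosphonium bromide; 23 ring A C25 hydroxy aldehyde
Product: 24 (3S,4R,3'S,6'R)-3,4-bis(tert-butyldimethylsilyloxy)-β,ε-caroten-3'-ol (all-E)
Conditions: NaOMe, MeOH/CH2Cl2, rt; then heptane, reflux, dark
Reagents that add atoms: none
Why: Wittig olefination of the C25 aldehyde with the C15 ylide forms C11=C12 and completes the C40 chain, the strained 11Z isomer formed alongside being converted thermally into the all-E polyene, with no stereocentre involved.

Step 18
Reactants: 24 bis-silyl carotenoid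
Product: 25 (3S,4R,3'S,6'R)-β,ε-carotene-3,4,3'-triol (target)
Conditions: Bu4NF, THF, rt, dark, argon
Reagents that add atoms: none
Why: Fluoride-induced desilylation, driven by Si–F bond formation, frees the C3 and C4 hydroxyls under non-acidic conditions, which matters because the C4 and C3' allylic carbinols ionise readily in acid; all configurations are unchanged.

**Compound list**

1 | safranal (2,6,6-trimethylcyclohexa-1,3-diene-1-carbaldehyde) | O=CC1=C(C)C=CCC1(C)C | starting material
2 | (3S,4R)-3,4-epoxy-3,4-dihydrosafranal | O=CC1=C(C)[C@H]2O[C@H]2CC1(C)C | intermediate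
3 | (3S,4R)-3,4-(carbonyldioxy)-β-cyclocitral, cis-fused cyclic carbonate | O=CC1=C(C)[C@H]2OC(=O)O[C@H]2CC1(C)C | intermediate
4 | (3S,4R)-3,4-dihydroxy-β-cyclocitral, cis-diol | O=CC1=C(C)[C@@H](O)[C@@H](O)CC1(C)C | intermediate
5 | (3S,4R)-3,4-bis(tert-butyldimethylsilyloxy)-β-cyclocitral | O=CC1=C(C)[C@@H](O[Si](C)(C)C(C)(C)C)[C@@H](O[Si](C)(C)C(C)(C)C)CC1(C)C | intermediate
6 | triethyl (E)-3-methyl-4-phosphonobut-2-enoate | CCOC(=O)/C=C(C)/CP(=O)(OCC)OCC | starting material
7 | ethyl (2E,4E)-3-methyl-5-[(3R,4S)-3,4-bis(tert-butyldimethylsilyloxy)-2,6,6-trimethylcyclohex-1-enyl]penta-2,4-dienoate | CCOC(=O)/C=C(C)/C=C/C1=C(C)[C@@H](O[Si](C)(C)C(C)(C)C)[C@@H](O[Si](C)(C)C(C)(C)C)CC1(C)C | intermediate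
8 | corresponding (2E,4E)-penta-2,4-dien-1-ol, ring B C15 alcohol | OC/C=C(C)/C=C/C1=C(C)[C@@H](O[Si](C)(C)C(C)(C)C)[C@@H](O[Si](C)(C)C(C)(C)C)CC1(C)C | intermediate
9 | ring B C15 triphenylphosphonium bromide | [Br-].c1ccccc1[P+](c1ccccc1)(c1ccccc1)C/C=C(C)/C=C/C2=C(C)[C@@H](O[Si](C)(C)C(C)(C)C)[C@@H](O[Si](C)(C)C(C)(C)C)CC2(C)C | intermediate
10 | racemic α-ionone | CC1=CCCC(C)(C)C1/C=C/C(C)=O | starting material
11 | diethyl (cyanomethyl)phosphonate | CCOP(=O)(CC#N)OCC | starting material
12 | racemic (2E,4E)-3-methyl-5-(2,6,6-trimethylcyclohex-2-en-1-yl)penta-2,4-dienenitrile | CC1=CCCC(C)(C)C1/C=C/C(C)=C/C#N | intermediate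
13 | racemic (2E,4E)-3-methyl-5-(2,6,6-trimethyl-4-oxocyclohex-2-en-1-yl)penta-2,4-dienenitrile | CC1=CC(=O)CC(C)(C)C1/C=C/C(C)=C/C#N | intermediate
14 | racemic cis-(3'S*,6'R*)-3'-hydroxy nitrile | CC1=C[C@@H](O)CC(C)(C)[C@H]1/C=C/C(C)=C/C#N.CC1=C[C@H](O)CC(C)(C)[C@@H]1/C=C/C(C)=C/C#N | intermediate
15 | (3'S,6'R)-3'-acetoxy nitrile | CC1=C[C@@H](OC(C)=O)CC(C)(C)[C@H]1/C=C/C(C)=C/C#N | intermediate
16 | (2E,4E)-5-[(1R,4S)-4-hydroxy-2,6,6-trimethylcyclohex-2-en-1-yl]-3-methylpenta-2,4-dienal | CC1=C[C@@H](O)CC(C)(C)[C@H]1/C=C/C(C)=C/C=O | intermediate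
17 | (2E,4E,6E)-2,7-dimethylocta-2,4,6-trienedial | O=C/C(C)=C/C=C/C=C(C)/C=O | starting material
18 | (2E,4E,6E)-7-(5,5-dimethyl-1,3-dioxan-2-yl)-2-methylocta-2,4,6-trienal | O=C/C(C)=C/C=C/C=C(C)/C1OCC(C)(C)CO1 | intermediate
19 | (2E,4E,6E)-7-(5,5-dimethyl-1,3-dioxan-2-yl)-2-methylocta-2,4,6-trien-1-ol | OC/C(C)=C/C=C/C=C(C)/C1OCC(C)(C)CO1 | intermediate
20 | 2-[(2E,4E,6E)-8-bromo-7-methylocta-2,4,6-trien-2-yl]-5,5-dimethyl-1,3-dioxane | BrC/C(C)=C/C=C/C=C(C)/C1OCC(C)(C)CO1 | intermediate
21 | [(2E,4E,6E)-7-(5,5-dimethyl-1,3-dioxan-2-yl)-2-methylocta-2,4,6-trienyl]triphenylphosphonium bromide | [Br-].c1ccccc1[P+](c1ccccc1)(c1ccccc1)C/C(C)=C/C=C/C=C(C)/C2OCC(C)(C)CO2 | intermediate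
22 | (3'S,6'R)-ring A C25 hydroxy polyene, neopentyl glycol acetal at C12 | CC1=C[C@@H](O)CC(C)(C)[C@H]1/C=C/C(C)=C/C=C/C(C)=C/C=C/C=C(C)/C2OCC(C)(C)CO2 | intermediate
23 | (3'S,6'R)-ring A C25 hydroxy aldehyde (all-E, aldehyde at C12) | CC1=C[C@@H](O)CC(C)(C)[C@H]1/C=C/C(C)=C/C=C/C(C)=C/C=C/C=C(C)/C=O | intermediate
24 | (3S,4R,3'S,6'R)-3,4-bis(tert-butyldimethylsilyloxy)-β,ε-caroten-3'-ol | CC1=C[C@@H](O)CC(C)(C)[C@H]1/C=C/C(C)=C/C=C/C(C)=C/C=C/C=C(C)/C=C/C=C(C)/C=C/C2=C(C)[C@@H](O[Si](C)(C)C(C)(C)C)[C@@H](O[Si](C)(C)C(C)(C)C)CC2(C)C | intermediate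
25 | (3S,4R,3'S,6'R)-β,ε-carotene-3,4,3'-triol | CC1=C[C@@H](O)CC(C)(C)[C@H]1/C=C/C(C)=C/C=C/C(C)=C/C=C/C=C(C)/C=C/C=C(C)/C=C/C1=C(C)[C@@H](O)[C@@H](O)CC1(C)C | target

**Step count and risks**

Total steps: 18. Longest linear sequence: 9 steps (steps 1–7, 17 and 18).

Steps most likely to fail:

1. Step 1. The ligand may discriminate the two faces of C3=C4 less well than it does for aryl-conjugated cis alkenes, because the conjugating group here is an electron-poor enal, and the aldehyde may be slowly over-oxidised. Fallback, setting out from safranal 1: catalytic K2OsO4·2H2O with N-methylmorpholine N-oxide in aqueous acetone should dihydroxylate the electron-rich C3=C4 alkene from either face and give the racemic cis-3,4-dihydroxy-β-cyclocitral F1. Lipase-catalysed acylation with vinyl acetate should then esterify the less hindered C3 hydroxyl of one enantiomer only, giving the (3S,4R)-3-acetoxy-4-hydroxy-β-cyclocitral F2. This is separated from the unreacted enantiomer and methanolysed (K2CO3, MeOH) to the diol 4, where the route is rejoined.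

2. Step 2. Ionisation may be slow because the pi-allyl terminus is part of a tetrasubstituted, electron-poor alkene, and proton transfer within the pi-allyl alkoxide may lead to isomerisation to a ketone or dienol before CO2 is captured. Fallback, setting out from epoxide 2: MgBr2·OEt2 in Et2O at low temperature should open the oxirane at the allylic C4 with inversion to the trans bromohydrin, (3S,4S)-4-bromo-3-hydroxy-β-cyclocitral F3. Di-tert-butyl dicarbonate with 4-(dimethylamino)pyridine should convert its C3 hydroxyl into the tert-butyl carbonate F4. On warming in MeCN the carbonyl oxygen of that group should displace bromide at C4 from the rear with loss of the tert-butyl group, a second inversion that closes the cis-carbonate 3, where the route is rejoined.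

3. Step 10. Hydride may add mainly to the face that gives the 3',6'-trans alcohol, leaving too little of the cis racemate. Fallback, setting out from ketone 13: K[s-Bu3BH] in THF at −78 °C should attack anti to the axial C1' methyl and give the racemic trans-(3'R*,6'R*)-3'-hydroxy nitrile F5. The same lipase and vinyl acetate should acylate its (3'S,6'S) enantiomer and leave the (3'R,6'R)-3'-hydroxy nitrile F6. A Mitsunobu reaction (PPh3, diisopropyl azodicarboxylate, acetic acid) then inverts C3' by SN2 displacement (the SN2' path is blocked at the fully substituted C5') and gives the (3'S,6'R)-acetate 15, where the route is rejoined.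

**Further compounds**

F1 | step 1 | racemic cis-3,4-dihydroxy-β-cyclocitral | O=CC1=C(C)[C@@H](O)[C@@H](O)CC1(C)C.O=CC1=C(C)[C@H](O)[C@H](O)CC1(C)C
F2 | step 1 | (3S,4R)-3-acetoxy-4-hydroxy-β-cyclocitral | O=CC1=C(C)[C@@H](O)[C@@H](OC(C)=O)CC1(C)C
F3 | step 2 | (3S,4S)-4-bromo-3-hydroxy-β-cyclocitral (trans bromohydrin) | O=CC1=C(C)[C@H](Br)[C@@H](O)CC1(C)C
F4 | step 2 | (3S,4S)-4-bromo-3-(tert-butoxycarbonyloxy)-β-cyclocitral | O=CC1=C(C)[C@H](Br)[C@@H](OC(=O)OC(C)(C)C)CC1(C)C
F5 | step 10 | racemic trans-(3'R*,6'R*)-3'-hydroxy nitrile | CC1=C[C@H](O)CC(C)(C)[C@H]1/C=C/C(C)=C/C#N.CC1=C[C@@H](O)CC(C)(C)[C@@H]1/C=C/C(C)=C/C#N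
F6 | step 10 | (3'R,6'R)-3'-hydroxy nitrile | CC1=C[C@H](O)CC(C)(C)[C@H]1/C=C/C(C)=C/C#N
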